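You ask for a quick number, and instead of two rate constants I need just their ratio. In the beta run complex with one exchanged reads 32.0% at 2.00 h and 31.9% at 3.00 h, so I take its making and its loss to side product to balance there, which puts c(incoming ligand)/c(complex with one exchanged) at that ratio. Counting the ligand left from the balance, I read 0.491: the selectivity factor s, the constant for starting complex meeting complex with one exchanged over that for starting complex meeting incoming ligand.

| flask | starting complex | incoming ligand | remark | time |
|---|---|---|---|---|
| beta | 0.50 M | 0.64 equiv | run made earlier |  |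
| eta | 0.50 M | 1.4 equiv | run made earlier |  |
| theta | 0.25 M | 0.95 equiv | run made earlier |  |
| flask | 0.50 M | 0.950 equiv |  | 6.0 h |

| run | time / h | complex with two exchanged / % | complex with one exchanged / % | side product / % |
|---|---|---|---|---|
| beta | 0.667 | 0.4 | 22.2 | 6.7 |
| beta | 1.33 | 0.6 | 30.2 | 16.0 |
| beta | 2.00 | 0.4 | 32.0 | 24.7 |
| beta | 3.00 | 1.0 | 31.9 | 35.1 |
| beta | 4.00 | 1.0 | 30.5 | 43.2 |
| beta | 5.00 | 0.3 | 29.4 | 48.9 |
| eta | 0.417 | 0.3 | 34.0 | 5.6 |
| eta | 0.667 | 0.8 | 43.0 | 9.5 |
| eta | 0.833 | 1.0 | 47.5 | 12.3 |
| eta | 1.33 | 1.3 | 53.6 | 19.7 |
| eta | 2.00 | 1.8 | 56.6 | 25.7 |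
| eta | 3.00 | 2.5 | 58.2 | 30.8 |
| eta | 5.00 | 2.0 | 56.2 | 34.0 |
| theta | 0.417 | 0 | 15.2 | 1.4 |
| theta | 1.33 | 0.8 | 31.9 | 7.5 |
| theta | 2.00 | 1.3 | 37.7 | 13.9 |
| theta | 3.00 | 1.0 | 42.0 | 20.2 |
| theta | 5.00 | 1.0 | 45.0 | 31.8 |

(readings scatter by 0.3 percentage points)

- percentages count the starting complex that a species holds: one side product counts as two

- complex with two exchanged present at 6.0 h, in percent of the starting complex charged
- complex with one exchanged present at 6.0 h, in percent of the starting complex charged
- side product present at 6.0 h, in percent of the starting complex charged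

I solve both ends. Late end: with those two steps, complex with one exchanged tops at the charge times s^(s/(1−s)), which for this flask is 47.8%. Ligand then stands at 23.5% of the complex charged, and the balances give side product 47.4% and starting complex 4.81%.

Early end: theta has the same equivalents at half the concentration, so if each step takes two partners, its 5.00 h is 2.50 h here. Its starting complex, by difference, is then 22.2%, falling at 0.505 h⁻¹ on this flask's clock, which leaves about 3.79% at 6.0 h, near the top's amount. So I say 47.8% and 47.4%, with complex with two exchanged near 1.50%.

Your forecast says 1.3%, 40.5% and 47%, with the words “This suggests exchange is reversible”; mine is higher on complex with one exchanged.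

The flask gives 1.43%, 43.7% and 47.0%.

    complex with three exchanged + incoming ligand → leaving ligand + complex with four exchanged (k = 2.10 M⁻¹ h⁻¹)
    starting complex + complex with one exchanged → side product (k = 0.880 M⁻¹ h⁻¹)
    incoming ligand → decomposition product (k = 0.00130 h⁻¹)
    complex with one exchanged + incoming ligand → leaving ligand + complex with two exchanged (k = 0.110 M⁻¹ h⁻¹)
    starting complex + incoming ligand → leaving ligand + complex with one exchanged (k = 1.90 M⁻¹ h⁻¹)
    complex with two exchanged + incoming ligand → leaving ligand + complex with three exchanged (k = 3.10 M⁻¹ h⁻¹)

At 6.0 h this flask's c(incoming ligand)/c(complex with one exchanged) is 0.369, under s, and complex with one exchanged is made at 0.579 of the rate it is used up. It goes to side product 2.7 times as fast as on to complex with two exchanged. In the neighbour charged with 0.380 equiv of incoming ligand the same ratio is 0.104, further under s, and complex with one exchanged stands at 12.3%.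

The numbers in the tables stem from a simulated flask on assumed constants, and the scatter is random.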